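The plan opens the butenolide at its C3'=C4' double bond and at the O1'–C2' ester bond, which leads back to an α-hydroxy methyl ketone. The feature used is the all-syn oxygen triad C14–C15–C5', framed by the sp2 carbons C13 and C4'. This triad is C2–C4 of D-glucose, whose C1, C5 and C6 become C13, C4' and the ring methyl group. In one operation an intramolecular Horner–Wadsworth–Emmons reaction forms C3'=C4' and closes the lactone ring without touching a stereocentre. Its precursor is the complete, fully silylated C25 skeleton with a diethylphosphonoacetate on O5' beside the C4' methyl ketone.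

Key step: step 26

**Remarks on structure and design**
- **Numbering:** labdane numbering is used for C1–C20, with C16 as the exocyclic methylene carbon on C13. The lactone is numbered O1', C2' (C=O), C3', C4', C5'.
- **Reading of the target:**
  - The decalin is trans-fused (5α-H, 9α-H, 10β-CH3).
  - C4 carries an equatorial 4α-CH2OH (C18) and an axial 4β-CH3 (C19).
  - The 6α-OH and 8α-OH are equatorial and the 8β-CH3 is axial.
  - C14, C15 and C5' (14S,15R,5'R) have the spatial arrangement of C2, C3 and C4 of D-glucose.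
- **What larixol lacks:** larixol supplies C5, C6, C9 and C10 but has a gem-dimethyl C4 and no oxygen at C8.
  - O8 is added in steps 2–3.
  - The missing C18 oxygen is added in steps 5–7 by hydrogen transfer to the neighbouring 6α-oxygen.
- **Protection of O8:** a free 8α-hydroxyl would close onto an activated C12 to give an 8α,12-tetrahydrofuran and would quench a C12 carbanion. O8 is therefore silylated before C12 is activated and stays silylated in the key precursor.
- **Protection of O14 and O15:** these are carried as two silyl ethers and not as a ketal.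
  - The diequatorial 2,3-diol of the pyranose accepts silyl groups directly.
  - The end game becomes a single fluoride step, with no aqueous acid on the tertiary C8 carbinol or the allylic C13–C14 unit.
- **Origin of the stereocentres:**
  - C5, C6, C9 and C10 come from larixol.
  - C8 is set in step 2 and kept in step 3.
  - C4 is set in step 5.
  - C14, C15 and C5' come from glucose.
- **Assumption:** lactols 16 and 21 are anomeric mixtures and 17–20 are drawn as β-anomers. The anomeric centre disappears in step 17, so its configuration has no consequence.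

## Part A: decalin iodide from larixol

Step 1
Reactants: 1 (+)-larixol
Product: 2 6α-hydroxy-14,15-dinorlabd-8(17)-en-13-one
Conditions: KMnO4, BnEt3NCl, CH2Cl2, 0 °C to rt
Reagents that add atoms: none
Why: Permanganate degradation of a tertiary vinyl carbinol: the vinyl group next to the C13 hydroxyl should be hydroxylated and cleaved down to the methyl ketone while the sterically screened 8(17)-methylene group and the hindered equatorial 6α-carbinol react more slowly, and no stereocentre is created.

Step 2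
Reactants: 2 6α-hydroxy-14,15-dinorlabd-8(17)-en-13-one
Product: 4 8α,17-epoxy-6α-hydroxy-13,14,15,16-tetranorlabdan-12-yl acetate, via epoxy ketone 3 (not isolated)
Conditions: CF3CO3H (preformed from urea·H2O2 and (CF3CO)2O), Na2HPO4, CH2Cl2, 0 °C to rt
Reagents that add atoms: trifluoroperacetic acid, OOC(=O)C(F)(F)F
Why: Prilezhaev epoxidation and Baeyer–Villiger oxidation in one flask: the peracid should reach the exocyclic alkene from the α face because the axial C20 methyl group shields the β face (the 6α-hydroxyl can also guide it), which sets C8 with oxygen α, and in the Criegee adduct of the ketone the primary C12 migrates in preference to methyl, the phosphate buffer protecting the spiro-epoxide from acid.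

Step 3
Reactants: 4 8α,17-epoxy-6α-hydroxy-13,14,15,16-tetranorlabdan-12-yl acetate
Product: 5 13,14,15,16-tetranorlabdane-6α,8α,12-triol
Conditions: LiAlH4, THF, 0 °C to reflux
Reagents that add atoms: none
Why: Hydride reduction with LiAlH4: SN2 attack at the unhindered C17 methylene opens the epoxide without breaking the C8–O bond, so that the 8α-hydroxyl and the axial 8β-methyl group result, and the acetate is cleaved to the C12 alcohol in the same operation.

Step 4
Reactants: 5 13,14,15,16-tetranorlabdane-6α,8α,12-triol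
Product: 7 6α-hydroxy-13,14,15,16-tetranorlabdan-12,8α-olide, via lactol 6 (not isolated)
Conditions: TEMPO (cat.), PhI(OAc)2, CH2Cl2, rt
Reagents that add atoms: none
Why: TEMPO oxidative lactonisation of a 1,4-diol: the oxoammonium salt oxidises only the unhindered primary C12 alcohol, the aldehyde is trapped by the C8 hydroxyl as lactol 6 and this is oxidised further, so that O8 and C12 are masked together and the hindered 6α-hydroxyl remains the only free alcohol.

Step 5
Reactants: 7 6α-hydroxy-13,14,15,16-tetranorlabdan-12,8α-olide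
Product: 9 6α,18-epoxy-13,14,15,16-tetranorlabdan-12,8α-olide, via 18-iodo alcohol 8 (not isolated)
Conditions: PhI(OAc)2, I2, cyclohexane–CH2Cl2, visible light, rt
Reagents that add atoms: none
Why: Suárez hypoiodite reaction (alkoxy-radical 1,5-hydrogen atom transfer followed by cyclic ether formation): the equatorial 6α-oxygen radical stands parallel to the equatorial 4α-methyl group across C5 and takes a hydrogen from it through a six-membered transition state, iodine captures the C18 radical and O6 displaces iodide, which makes C4 a stereocentre with the oxidised carbon α and the out-of-reach axial 4β-methyl group unchanged.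

Step 6
Reactants: 9 6α,18-epoxy-13,14,15,16-tetranorlabdan-12,8α-olide
Product: 10 13,14,15,16-tetranorlabdane-12,8α:18,6α-diolide
Conditions: RuCl3·xH2O (cat.), NaIO4, MeCN–EtOAc–H2O, rt
Reagents that add atoms: sodium periodate (oxygen passed on by way of RuO4), [Na+].[O-]I(=O)(=O)=O
Why: RuO4 oxidation of a cyclic ether to a lactone: the open C18 methylene group next to oxygen should be attacked, whereas the only other α-hydrogen, axial 6β-H, is screened by the axial C19 and C20 methyl groups, and the first lactone is inert.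

Step 7
Reactants: 10 13,14,15,16-tetranorlabdane-12,8α:18,6α-diolide
Product: 11 13,14,15,16-tetranorlabdane-6α,8α,12,18-tetraol
Conditions: LiAlH4, THF, reflux
Reagents that add atoms: none
Why: LiAlH4 reduction of both lactones to diols: only acyl C–O bonds are broken, so C4, C6 and C8 keep their configuration and the 18-hydroxymethyl group of the target appears.

Step 8
Reactants: 11 13,14,15,16-tetranorlabdane-6α,8α,12,18-tetraol
Product: 12 6α,8α,12,18-tetrakis(tert-butyldimethylsilyloxy)-13,14,15,16-tetranorlabdane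
Conditions: TBSOTf (excess), 2,6-lutidine, CH2Cl2, 0 to 35 °C
Reagents that add atoms: tert-butyldimethylsilyl triflate, CC(C)(C)[Si](C)(C)OS(=O)(=O)C(F)(F)F
Why: Exhaustive silylation with a silyl triflate and a hindered pyridine base, a reagent pair strong enough for the hindered 6α- and the tertiary 8α-hydroxyl; covering O8 is essential because a free 8α-hydroxyl would close onto an activated C12 and would quench a C12 carbanion.

Step 9
Reactants: 12 6α,8α,12,18-tetrakis(tert-butyldimethylsilyloxy)-13,14,15,16-tetranorlabdane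
Product: 13 6α,8α,18-tris(tert-butyldimethylsilyloxy)-13,14,15,16-tetranorlabdan-12-ol
Conditions: CSA (cat.), MeOH–CH2Cl2, −10 °C
Reagents that add atoms: none
Why: Sterically controlled acid-catalysed methanolysis of silyl ethers: the unbranched primary C12 ether should be cleaved well before the neopentyl C18, the secondary C6 and the tertiary C8 ethers.

Step 10
Reactants: 13 6α,8α,18-tris(tert-butyldimethylsilyloxy)-13,14,15,16-tetranorlabdan-12-ol
Product: 14 6α,8α,18-tris(tert-butyldimethylsilyloxy)-12-iodo-13,14,15,16-tetranorlabdane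
Conditions: I2, PPh3, imidazole, CH2Cl2, 0 °C to rt
Reagents that add atoms: iodine, II
Why: Appel-type iodination (Garegg–Samuelsson conditions): the alkoxyphosphonium salt of the primary alcohol is displaced by iodide in an SN2 step under nearly neutral conditions that leave the silyl ethers alone.

## Part B: 6-deoxygluconic amide from D-glucose

Step 11
Reactants: 15 D-glucose
Product: 16 4,6-O-[(R)-4-methoxybenzylidene]-D-glucopyranose
Conditions: 4-MeOC6H4CH(OMe)2, p-TsOH (cat.), DMF, 50 °C, reduced pressure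
Reagents that add atoms: 4-methoxybenzaldehyde dimethyl acetal, COc1ccc(C(OC)OC)cc1
Why: Acid-catalysed transacetalisation under thermodynamic control: the 4,6-diol of the pyranose form gives the trans-fused 1,3-dioxane with the aryl group equatorial, which separates O4 and O6 from O1–O3.

Step 12
Reactants: 16 4,6-O-[(R)-4-methoxybenzylidene]-D-glucopyranose
Product: 17 tert-butyldimethylsilyl 2,3-bis-O-(tert-butyldimethylsilyl)-4,6-O-(4-methoxybenzylidene)-β-D-glucopyranoside
Conditions: TBSOTf, 2,6-lutidine, CH2Cl2, 0 °C to rt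
Reagents that add atoms: tert-butyldimethylsilyl triflate, CC(C)(C)[Si](C)(C)OS(=O)(=O)C(F)(F)F
Why: Silylation with a silyl triflate: the diequatorial 2,3-diol, which cannot carry a strain-free five-membered ketal, takes the two silyl ethers that later protect O14 and O15, and the anomeric hydroxyl is covered at the same time.

Step 13
Reactants: 17 tert-butyldimethylsilyl 2,3-bis-O-(tert-butyldimethylsilyl)-4,6-O-(4-methoxybenzylidene)-β-D-glucopyranoside
Product: 18 tert-butyldimethylsilyl 2,3-bis-O-(tert-butyldimethylsilyl)-4-O-(4-methoxybenzyl)-β-D-glucopyranoside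
Conditions: i-Bu2AlH, toluene, −78 to 0 °C
Reagents that add atoms: none
Why: Regioselective reductive opening of a 4-methoxybenzylidene acetal: the aluminium hydride binds the less hindered O6, the C–O6 bond breaks and hydride goes to the oxocarbenium ion, so that the 4-methoxybenzyl group stays on O4 and the primary 6-hydroxyl is freed.

Step 14
Reactants: 18 tert-butyldimethylsilyl 2,3-bis-O-(tert-butyldimethylsilyl)-4-O-(4-methoxybenzyl)-β-D-glucopyranoside
Product: 19 tert-butyldimethylsilyl 2,3-bis-O-(tert-butyldimethylsilyl)-6-deoxy-6-iodo-4-O-(4-methoxybenzyl)-β-D-glucopyranoside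
Conditions: I2, PPh3, imidazole, toluene, 60 °C
Reagents that add atoms: iodine, II
Why: Garegg–Samuelsson iodination, an SN2 displacement at the primary C6 that does not affect the ring stereocentres.

Step 15
Reactants: 19 tert-butyldimethylsilyl 2,3-bis-O-(tert-butyldimethylsilyl)-6-deoxy-6-iodo-4-O-(4-methoxybenzyl)-β-D-glucopyranoside
Product: 20 tert-butyldimethylsilyl 2,3-bis-O-(tert-butyldimethylsilyl)-6-deoxy-4-O-(4-methoxybenzyl)-β-D-glucopyranoside
Conditions: Bu3SnH, AIBN (cat.), toluene, 85 °C
Reagents that add atoms: none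
Why: Radical chain dehalogenation with a tin hydride: the primary C6 radical abstracts hydrogen, which turns C6 into the methyl group of the future lactone under neutral conditions.

Step 16
Reactants: 20 tert-butyldimethylsilyl 2,3-bis-O-(tert-butyldimethylsilyl)-6-deoxy-4-O-(4-methoxybenzyl)-β-D-glucopyranoside
Product: 21 2,3-bis-O-(tert-butyldimethylsilyl)-6-deoxy-4-O-(4-methoxybenzyl)-D-glucopyranose
Conditions: Bu4NF, AcOH, THF, −20 to 0 °C
Reagents that add atoms: none
Why: Chemoselective desilylation at the anomeric centre: the silyl acetal oxygen is the best leaving group in the molecule, so that acetic-acid-buffered fluoride at low temperature should remove it before the hindered secondary silyl ethers and without silyl migration.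

Step 17
Reactants: 21 2,3-bis-O-(tert-butyldimethylsilyl)-6-deoxy-4-O-(4-methoxybenzyl)-D-glucopyranose
Product: 22 2,3-bis-O-(tert-butyldimethylsilyl)-6-deoxy-4-O-(4-methoxybenzyl)-D-glucono-1,5-lactone
Conditions: Dess–Martin periodinane, CH2Cl2, rt
Reagents that add atoms: none
Why: Dess–Martin oxidation of a lactol to the δ-lactone, which removes the anomeric stereocentre and brings C1 to the acid level under non-epimerising conditions.

Step 18
Reactants: 22 2,3-bis-O-(tert-butyldimethylsilyl)-6-deoxy-4-O-(4-methoxybenzyl)-D-glucono-1,5-lactone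
Product: 23 2,3-bis-O-(tert-butyldimethylsilyl)-6-deoxy-4-O-(4-methoxybenzyl)-N-methoxy-N-methyl-D-gluconamide
Conditions: MeONHMe·HCl, AlMe3, CH2Cl2, 0 °C to rt
Reagents that add atoms: N,O-dimethylhydroxylamine hydrochloride, CNOC.Cl
Why: Aminolysis of a lactone with an aluminium amide (Weinreb amide synthesis): ring opening frees O5 as the only hydroxyl group and thus tells it apart from O4 without a further protecting-group exchange.

Step 19
Reactants: 23 2,3-bis-O-(tert-butyldimethylsilyl)-6-deoxy-4-O-(4-methoxybenzyl)-N-methoxy-N-methyl-D-gluconamide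
Product: 24 2,3-bis-O-(tert-butyldimethylsilyl)-6-deoxy-4-O-(4-methoxybenzyl)-5-O-(triethylsilyl)-N-methoxy-N-methyl-D-gluconamide
Conditions: TESOTf, 2,6-lutidine, CH2Cl2, −40 °C
Reagents that add atoms: triethylsilyl triflate, CC[Si](CC)(CC)OS(=O)(=O)C(F)(F)F
Why: Silylation with triethylsilyl triflate at low temperature, fast enough to outrun relactonisation, puts on O5 a group that is more labile than every tert-butyldimethylsilyl ether.

## Part C: union, key step and release of the target

Step 20
Reactants: 14 6α,8α,18-tris(tert-butyldimethylsilyloxy)-12-iodo-13,14,15,16-tetranorlabdane; 24 2,3-bis-O-(tert-butyldimethylsilyl)-6-deoxy-4-O-(4-methoxybenzyl)-5-O-(triethylsilyl)-N-methoxy-N-methyl-D-gluconamide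
Product: 26 C13 ketone (full C12–C13-linked carbon chain; 6,8,14,15,18-penta-O-TBS; 5'-O-PMB; 4'-O-TES), via organolithium 25 (not isolated)
Conditions: 14, t-BuLi (2 equiv per iodide), Et2O–pentane, −78 °C; then 24, −78 to −40 °C; aq. NH4Cl
Reagents that add atoms: none
Why: Lithium–iodine exchange followed by the Weinreb ketone synthesis: two equivalents of t-BuLi convert the primary iodide into organolithium 25, which is kept at −78 °C to avoid silyl migration from O8, and the N-methoxy-N-methylamide accepts only one equivalent of it, forming the C12–C13 bond without touching C14.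

Step 21
Reactants: 26 C13 ketone
Product: 27 13(16)-methylene compound (6,8,14,15,18-penta-O-TBS; 5'-O-PMB; 4'-O-TES)
Conditions: Cp2TiMe2, toluene, 70 °C, dark
Reagents that add atoms: dimethyltitanocene Cp2TiMe2, C[Ti](C)(C1C=CC=C1)C1C=CC=C1
Why: Petasis methylenation: the non-basic titanium methylidene formed on heating converts the hindered, enolisable α-silyloxy ketone into the 13(16)-alkene by way of an oxatitanacyclobutane, so that C14 is not epimerised and the C15 silyloxy group is not eliminated.

Step 22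
Reactants: 27 13(16)-methylene compound
Product: 28 C4' carbinol (6,8,14,15,18-penta-O-TBS; 5'-O-PMB)
Conditions: PPTS (cat.), MeOH–CH2Cl2, 0 °C
Reagents that add atoms: none
Why: Selective acid-catalysed methanolysis: the triethylsilyl ether is cleaved far faster than the tert-butyldimethylsilyl ethers, none of which now sits on an unhindered primary carbon.

Step 23
Reactants: 28 C4' carbinol
Product: 29 C4' methyl ketone (6,8,14,15,18-penta-O-TBS; 5'-O-PMB)
Conditions: Dess–Martin periodinane, CH2Cl2, 0 °C to rt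
Reagents that add atoms: none
Why: Dess–Martin oxidation of the secondary alcohol gives the C4' methyl ketone under neutral conditions and removes the former C5 stereocentre of glucose, which the target does not need.

Step 24
Reactants: 29 C4' methyl ketone
Product: 30 5'-hydroxy-4'-ketone (6,8,14,15,18-penta-O-TBS)
Conditions: DDQ, CH2Cl2–pH 7 buffer (NaH2PO4/Na2HPO4), 0 °C
Reagents that add atoms: none
Why: Oxidative cleavage of the 4-methoxybenzyl ether with DDQ in buffered wet solvent: only the electron-rich benzylic position is oxidised, and the neutral medium should prevent α-ketol rearrangement or epimerisation at C5'.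

Step 25
Reactants: 30 5'-hydroxy-4'-ketone; 31 diethylphosphonoacetic acid
Product: 32 protected seco-lactone (5'-O-diethylphosphonoacetate; C4' methyl ketone; 6,8,14,15,18-penta-O-TBS)
Conditions: EDC·HCl, DMAP (cat.), CH2Cl2, 0 °C
Reagents that add atoms: none
Why: Carbodiimide (Steglich) esterification: O5' is the only free hydroxyl group, and the mild conditions at 0 °C with catalytic DMAP should leave C5' intact.

Step 26
Reactants: 32 protected seco-lactone
Product: 33 protected target (butenolide; 6,8,14,15,18-penta-O-TBS)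
Conditions: LiCl, i-Pr2NEt, MeCN, 0 °C to rt
Reagents that add atoms: none
Why: Lithium-assisted deprotonation of the doubly activated phosphonoacetate CH2 by the tertiary amine gives a chelated phosphonate carbanion that adds to the neighbouring C4' ketone, and the oxaphosphetane so formed collapses with loss of diethyl phosphate to leave the endocyclic C3'=C4' alkene. The closest known reaction type is the intramolecular Horner–Wadsworth–Emmons olefination of α-(phosphonoacetoxy) ketones under Masamune–Roush conditions, a standard entry to butenolides. The one ring formed, O1'–C2'–C3'–C4'–C5', closes in the 5-exo-trig mode, since the carbanion attacks a carbonyl group whose C=O bond lies outside the new ring. No stereocentre is created, and C14, C15 and C5' keep the configuration they had as C2, C3 and C4 of D-glucose. The selectivity required is deprotonation at C3' only, without enolisation of the ketone towards C5', which would cause epimerisation or β-elimination of the C15 silyloxy group; the large acidity gap between the lithium-bound phosphonoacetate and the ketone, the weak amine base and the speed of five-ring closure should secure it. The same weak base should also spare the acidic γ-hydrogen at C5' of the finished butenolide, and the silyl ethers and the 13(16)-alkene are spectators.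

Step 27
Reactants: 33 protected target
Product: 34 CNP0301623.1
Conditions: HF·pyridine, THF, 0 °C to rt (polyethylene vessel)
Reagents that add atoms: none
Why: Fluoride-driven global desilylation: the strength of the Si–F bond removes all five silyl ethers under weakly acidic, non-aqueous conditions that should neither epimerise C5' (as basic fluoride could) nor ionise the tertiary C8 carbinol or the allylic C14 position.

## Compound list

1 | (+)-larixol, (13S)-labda-8(17),14-diene-6α,13-diol | C=C[C@@](C)(O)CC[C@@H]1[C@@]2(C)CCCC(C)(C)[C@@H]2[C@@H](O)CC1=C | starting material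
2 | 6α-hydroxy-14,15-dinorlabd-8(17)-en-13-one | CC(=O)CC[C@@H]1[C@@]2(C)CCCC(C)(C)[C@@H]2[C@@H](O)CC1=C | intermediate
3 | 8α,17-epoxy-6α-hydroxy-14,15-dinorlabdan-13-one (not isolated) | CC(=O)CC[C@@H]1[C@@]2(C)CCCC(C)(C)[C@@H]2[C@@H](O)C[C@]13CO3 | intermediate
4 | 8α,17-epoxy-6α-hydroxy-13,14,15,16-tetranorlabdan-12-yl acetate | CC(=O)OCC[C@@H]1[C@@]2(C)CCCC(C)(C)[C@@H]2[C@@H](O)C[C@]13CO3 | intermediate
5 | 13,14,15,16-tetranorlabdane-6α,8α,12-triol | OCC[C@@H]1[C@@]2(C)CCCC(C)(C)[C@@H]2[C@@H](O)C[C@@]1(C)O | intermediate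
6 | 8α,12-epoxy-13,14,15,16-tetranorlabdane-6α,12-diol (lactol, not isolated) | OC1C[C@@H]2[C@@]3(C)CCCC(C)(C)[C@@H]3[C@@H](O)C[C@@]2(C)O1 | intermediate
7 | 6α-hydroxy-13,14,15,16-tetranorlabdan-12,8α-olide | O=C1C[C@@H]2[C@@]3(C)CCCC(C)(C)[C@@H]3[C@@H](O)C[C@@]2(C)O1 | intermediate
8 | 6α-hydroxy-18-iodo-13,14,15,16-tetranorlabdan-12,8α-olide (not isolated) | O=C1C[C@@H]2[C@@]3(C)CCC[C@@](C)(CI)[C@@H]3[C@@H](O)C[C@@]2(C)O1 | intermediate
9 | 6α,18-epoxy-13,14,15,16-tetranorlabdan-12,8α-olide | O=C1C[C@@H]2[C@@]3(C)CCC[C@@](C)(CO4)[C@@H]3[C@@H]4C[C@@]2(C)O1 | intermediate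
10 | 13,14,15,16-tetranorlabdane-12,8α:18,6α-diolide | O=C1C[C@@H]2[C@@]3(C)CCC[C@@](C)(C(=O)O4)[C@@H]3[C@@H]4C[C@@]2(C)O1 | intermediate
11 | 13,14,15,16-tetranorlabdane-6α,8α,12,18-tetraol | OCC[C@@H]1[C@@]2(C)CCC[C@@](C)(CO)[C@@H]2[C@@H](O)C[C@@]1(C)O | intermediate
12 | 6α,8α,12,18-tetrakis(tert-butyldimethylsilyloxy)-13,14,15,16-tetranorlabdane | CC(C)(C)[Si](C)(C)OCC[C@@H]1[C@@]2(C)CCC[C@@](C)(CO[Si](C)(C)C(C)(C)C)[C@@H]2[C@@H](O[Si](C)(C)C(C)(C)C)C[C@@]1(C)O[Si](C)(C)C(C)(C)C | intermediate
13 | 6α,8α,18-tris(tert-butyldimethylsilyloxy)-13,14,15,16-tetranorlabdan-12-ol | OCC[C@@H]1[C@@]2(C)CCC[C@@](C)(CO[Si](C)(C)C(C)(C)C)[C@@H]2[C@@H](O[Si](C)(C)C(C)(C)C)C[C@@]1(C)O[Si](C)(C)C(C)(C)C | intermediate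
14 | 6α,8α,18-tris(tert-butyldimethylsilyloxy)-12-iodo-13,14,15,16-tetranorlabdane | ICC[C@@H]1[C@@]2(C)CCC[C@@](C)(CO[Si](C)(C)C(C)(C)C)[C@@H]2[C@@H](O[Si](C)(C)C(C)(C)C)C[C@@]1(C)O[Si](C)(C)C(C)(C)C | intermediate
15 | D-glucose | O=C[C@H](O)[C@@H](O)[C@H](O)[C@H](O)CO | starting material
16 | 4,6-O-[(R)-4-methoxybenzylidene]-D-glucopyranose (anomeric mixture) | OC1O[C@@H]2CO[C@@H](c3ccc(OC)cc3)O[C@H]2[C@H](O)[C@H]1O | intermediate
17 | tert-butyldimethylsilyl 2,3-bis-O-TBS-4,6-O-(4-methoxybenzylidene)-β-D-glucopyranoside | CC(C)(C)[Si](C)(C)O[C@@H]1O[C@@H]2CO[C@@H](c3ccc(OC)cc3)O[C@H]2[C@H](O[Si](C)(C)C(C)(C)C)[C@H]1O[Si](C)(C)C(C)(C)C | intermediate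
18 | tert-butyldimethylsilyl 2,3-bis-O-TBS-4-O-(4-methoxybenzyl)-β-D-glucopyranoside | CC(C)(C)[Si](C)(C)O[C@@H]1O[C@H](CO)[C@@H](OCc2ccc(OC)cc2)[C@H](O[Si](C)(C)C(C)(C)C)[C@H]1O[Si](C)(C)C(C)(C)C | intermediate
19 | tert-butyldimethylsilyl 2,3-bis-O-TBS-6-deoxy-6-iodo-4-O-(4-methoxybenzyl)-β-D-glucopyranoside | CC(C)(C)[Si](C)(C)O[C@@H]1O[C@H](CI)[C@@H](OCc2ccc(OC)cc2)[C@H](O[Si](C)(C)C(C)(C)C)[C@H]1O[Si](C)(C)C(C)(C)C | intermediate
20 | tert-butyldimethylsilyl 2,3-bis-O-TBS-6-deoxy-4-O-(4-methoxybenzyl)-β-D-glucopyranoside | CC(C)(C)[Si](C)(C)O[C@@H]1O[C@H](C)[C@@H](OCc2ccc(OC)cc2)[C@H](O[Si](C)(C)C(C)(C)C)[C@H]1O[Si](C)(C)C(C)(C)C | intermediate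
21 | 2,3-bis-O-TBS-6-deoxy-4-O-(4-methoxybenzyl)-D-glucopyranose (anomeric mixture) | OC1O[C@H](C)[C@@H](OCc2ccc(OC)cc2)[C@H](O[Si](C)(C)C(C)(C)C)[C@H]1O[Si](C)(C)C(C)(C)C | intermediate
22 | 2,3-bis-O-TBS-6-deoxy-4-O-(4-methoxybenzyl)-D-glucono-1,5-lactone | O=C1O[C@H](C)[C@@H](OCc2ccc(OC)cc2)[C@H](O[Si](C)(C)C(C)(C)C)[C@H]1O[Si](C)(C)C(C)(C)C | intermediate
23 | 2,3-bis-O-TBS-6-deoxy-4-O-(4-methoxybenzyl)-N-methoxy-N-methyl-D-gluconamide | CON(C)C(=O)[C@H](O[Si](C)(C)C(C)(C)C)[C@@H](O[Si](C)(C)C(C)(C)C)[C@H](OCc1ccc(OC)cc1)[C@H](O)C | intermediate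
24 | 2,3-bis-O-TBS-6-deoxy-4-O-(4-methoxybenzyl)-5-O-TES-N-methoxy-N-methyl-D-gluconamide | CON(C)C(=O)[C@H](O[Si](C)(C)C(C)(C)C)[C@@H](O[Si](C)(C)C(C)(C)C)[C@H](OCc1ccc(OC)cc1)[C@H](O[Si](CC)(CC)CC)C | intermediate
25 | 6α,8α,18-tris(tert-butyldimethylsilyloxy)-13,14,15,16-tetranorlabdan-12-yllithium (not isolated) | [Li]CC[C@@H]1[C@@]2(C)CCC[C@@](C)(CO[Si](C)(C)C(C)(C)C)[C@@H]2[C@@H](O[Si](C)(C)C(C)(C)C)C[C@@]1(C)O[Si](C)(C)C(C)(C)C | intermediate
26 | C13 ketone; 6,8,14,15,18-penta-O-TBS, 5'-O-PMB, 4'-O-TES | O=C(CC[C@@H]1[C@@]2(C)CCC[C@@](C)(CO[Si](C)(C)C(C)(C)C)[C@@H]2[C@@H](O[Si](C)(C)C(C)(C)C)C[C@@]1(C)O[Si](C)(C)C(C)(C)C)[C@H](O[Si](C)(C)C(C)(C)C)[C@@H](O[Si](C)(C)C(C)(C)C)[C@H](OCc1ccc(OC)cc1)[C@H](O[Si](CC)(CC)CC)C | intermediate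
27 | 13(16)-methylene compound; 6,8,14,15,18-penta-O-TBS, 5'-O-PMB, 4'-O-TES | C=C(CC[C@@H]1[C@@]2(C)CCC[C@@](C)(CO[Si](C)(C)C(C)(C)C)[C@@H]2[C@@H](O[Si](C)(C)C(C)(C)C)C[C@@]1(C)O[Si](C)(C)C(C)(C)C)[C@H](O[Si](C)(C)C(C)(C)C)[C@@H](O[Si](C)(C)C(C)(C)C)[C@H](OCc1ccc(OC)cc1)[C@H](O[Si](CC)(CC)CC)C | intermediate
28 | C4' carbinol; 6,8,14,15,18-penta-O-TBS, 5'-O-PMB | C=C(CC[C@@H]1[C@@]2(C)CCC[C@@](C)(CO[Si](C)(C)C(C)(C)C)[C@@H]2[C@@H](O[Si](C)(C)C(C)(C)C)C[C@@]1(C)O[Si](C)(C)C(C)(C)C)[C@H](O[Si](C)(C)C(C)(C)C)[C@@H](O[Si](C)(C)C(C)(C)C)[C@H](OCc1ccc(OC)cc1)[C@H](O)C | intermediate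
29 | C4' methyl ketone; 6,8,14,15,18-penta-O-TBS, 5'-O-PMB | C=C(CC[C@@H]1[C@@]2(C)CCC[C@@](C)(CO[Si](C)(C)C(C)(C)C)[C@@H]2[C@@H](O[Si](C)(C)C(C)(C)C)C[C@@]1(C)O[Si](C)(C)C(C)(C)C)[C@H](O[Si](C)(C)C(C)(C)C)[C@@H](O[Si](C)(C)C(C)(C)C)[C@H](OCc1ccc(OC)cc1)C(C)=O | intermediate
30 | 5'-hydroxy-4'-ketone; 6,8,14,15,18-penta-O-TBS | C=C(CC[C@@H]1[C@@]2(C)CCC[C@@](C)(CO[Si](C)(C)C(C)(C)C)[C@@H]2[C@@H](O[Si](C)(C)C(C)(C)C)C[C@@]1(C)O[Si](C)(C)C(C)(C)C)[C@H](O[Si](C)(C)C(C)(C)C)[C@@H](O[Si](C)(C)C(C)(C)C)[C@H](O)C(C)=O | intermediate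
31 | diethylphosphonoacetic acid | OC(=O)CP(=O)(OCC)OCC | starting material
32 | protected seco-lactone: 5'-O-diethylphosphonoacetate, C4' methyl ketone, 6,8,14,15,18-penta-O-TBS (key precursor) | C=C(CC[C@@H]1[C@@]2(C)CCC[C@@](C)(CO[Si](C)(C)C(C)(C)C)[C@@H]2[C@@H](O[Si](C)(C)C(C)(C)C)C[C@@]1(C)O[Si](C)(C)C(C)(C)C)[C@H](O[Si](C)(C)C(C)(C)C)[C@@H](O[Si](C)(C)C(C)(C)C)[C@H](OC(=O)CP(=O)(OCC)OCC)C(C)=O | intermediate
33 | protected target: butenolide, 6,8,14,15,18-penta-O-TBS (key product) | C=C(CC[C@@H]1[C@@]2(C)CCC[C@@](C)(CO[Si](C)(C)C(C)(C)C)[C@@H]2[C@@H](O[Si](C)(C)C(C)(C)C)C[C@@]1(C)O[Si](C)(C)C(C)(C)C)[C@H](O[Si](C)(C)C(C)(C)C)[C@@H](O[Si](C)(C)C(C)(C)C)[C@@H]1OC(=O)C=C1C | intermediate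
34 | CNP0301623.1 | C=C(CC[C@@H]1[C@@]2(C)CCC[C@@](C)(CO)[C@@H]2[C@@H](O)C[C@@]1(C)O)[C@H](O)[C@@H](O)[C@@H]1OC(=O)C=C1C | target

## Step count and risks

Total step count: 27. Longest linear sequence: 18 steps (steps 1–10 and 20–27, from larixol).

**Step 5 (C18–H oxidation).** β-Scission of the C5–C6 bond of the alkoxy radical could compete with the intended hydrogen shift. A slow hydrogen transfer could also let unselective iodine chemistry take over. The fallback sets out from 7 and attacks the same C–H bond by the Barton nitrite photolysis, in which the radical pair is generated without any oxidant in the flask.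
- NOCl in pyridine would give the 6α-nitrite ester F1.
- Irradiation (mercury lamp, Pyrex, toluene) and thermal tautomerisation of the nitroso compound would give the 18-aldoxime F2.
- Deoximation with aqueous NaHSO3 followed by dilute acid would free the aldehyde, which closes onto O6 as the 6α,18-lactol F3.
- LiAlH4 would then reduce F3 and the 12,8α-lactone together, and the route is rejoined at tetraol 11, so that step 6 is bypassed as well.

**Step 2 (epoxidation and Baeyer–Villiger oxidation in one flask).** Acid-induced opening or rearrangement of the spiro-epoxide may occur during the slower oxygen-insertion stage. The fallback sets out from 1, installs O8 before the side chain is touched, and rejoins the route at 7. It replaces steps 1–4 by five operations.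
- mCPBA with NaHCO3 would epoxidise only the more electron-rich 8(17)-alkene to 8α,17-epoxylarixol F4.
- LiAlH4 would give labd-14-ene-6α,8α,13-triol F5.
- Ac2O in pyridine would acetylate the only secondary hydroxyl to the 6-acetate F6.
- RuCl3 (cat.) with NaIO4 would degrade the hydroxy-vinyl side chain, by way of the C13 ketone and its cyclic enol ether with O8, to the 6α-acetoxy-12,8α-lactone F7.
- K2CO3 in MeOH would remove the acetate to give 7.

**Step 9 (selective desilylation).** The neopentyl C18 silyl ether may be lost alongside the C12 one, or the reaction may stall before conversion is complete. The fallback sets out from tetraol 11, makes the distinction by acylation instead, and returns at 13. It costs one step more than steps 8–9.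
- Pivaloyl chloride in pyridine at −20 °C would acylate only the unbranched primary C12 hydroxyl to the 12-pivalate F8.
- TBSOTf and 2,6-lutidine would silylate O6, O8 and O18 to the tris-silyl pivalate F9.
- i-Bu2AlH would remove the pivalate reductively to give 13.

## Further compounds

F1 | step 5 | 6α-nitrosooxy-13,14,15,16-tetranorlabdan-12,8α-olide | O=C1C[C@@H]2[C@@]3(C)CCCC(C)(C)[C@@H]3[C@@H](ON=O)C[C@@]2(C)O1
F2 | step 5 | 6α-hydroxy-18-(hydroxyimino)-13,14,15,16-tetranorlabdan-12,8α-olide | O=C1C[C@@H]2[C@@]3(C)CCC[C@@](C)(C=NO)[C@@H]3[C@@H](O)C[C@@]2(C)O1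
F3 | step 5 | 6α,18-epoxy-18-hydroxy-13,14,15,16-tetranorlabdan-12,8α-olide | O=C1C[C@@H]2[C@@]3(C)CCC[C@@](C)(C(O)O4)[C@@H]3[C@@H]4C[C@@]2(C)O1
F4 | step 2 | 8α,17-epoxylarixol | C=C[C@@](C)(O)CC[C@@H]1[C@@]2(C)CCCC(C)(C)[C@@H]2[C@@H](O)C[C@]13CO3
F5 | step 2 | (13S)-labd-14-ene-6α,8α,13-triol | C=C[C@@](C)(O)CC[C@@H]1[C@@]2(C)CCCC(C)(C)[C@@H]2[C@@H](O)C[C@@]1(C)O
F6 | step 2 | (13S)-8α,13-dihydroxylabd-14-en-6α-yl acetate | C=C[C@@](C)(O)CC[C@@H]1[C@@]2(C)CCCC(C)(C)[C@@H]2[C@@H](OC(C)=O)C[C@@]1(C)O
F7 | step 2 | 6α-acetoxy-13,14,15,16-tetranorlabdan-12,8α-olide | O=C1C[C@@H]2[C@@]3(C)CCCC(C)(C)[C@@H]3[C@@H](OC(C)=O)C[C@@]2(C)O1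
F8 | step 9 | 6α,8α,18-trihydroxy-13,14,15,16-tetranorlabdan-12-yl pivalate | CC(C)(C)C(=O)OCC[C@@H]1[C@@]2(C)CCC[C@@](C)(CO)[C@@H]2[C@@H](O)C[C@@]1(C)O
F9 | step 9 | 6α,8α,18-tris(tert-butyldimethylsilyloxy)-13,14,15,16-tetranorlabdan-12-yl pivalate | CC(C)(C)C(=O)OCC[C@@H]1[C@@]2(C)CCC[C@@](C)(CO[Si](C)(C)C(C)(C)C)[C@@H]2[C@@H](O[Si](C)(C)C(C)(C)C)C[C@@]1(C)O[Si](C)(C)C(C)(C)C
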